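**Retrosynthetic overview**

- The 3‑methyltetronic acid is the only ring made (the furan is bought as 3‑bromofuran); it is closed last by Dieckmann condensation of an α‑propanoyloxy methyl ester.
- That ester comes from an (E)‑alkenyl bromide, methyl (R)‑glycidate and propanoyl chloride; copper‑catalysed epoxide opening carries the glycidate stereocentre into C5.
- The (E,E)‑diene and the C–C bond to the methyl stereocentre come from a 1,2‑boronate shift (Zweifel type) between a secondary boronic ester and a (1Z,3E)‑dienyllithium; this is the proposed new step.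
- The methyl stereocentre comes from a sparteine‑controlled lithiation–borylation of hex‑4‑yn‑1‑ol benzoate, in which methyl shifts 1,2 from boron to carbon; hydrozirconation–bromination then gives the alkenyl bromide.
- The dienyl iodide comes from 3‑bromofuran, oxetane, acetylide, AlMe3 (carboalumination) and acetylene (carbocupration).

Assumption: every reagent named on a "Reagents that add atoms" line is bought as such. Nothing here has been run; conditions and selectivities are expectations from the reaction classes named.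

**Step 1**
Reactants: 1 3-bromofuran; 2 oxetane
Product: 4 3-(furan-3-yl)propan-1-ol, via furan-3-yllithium 3 (not isolated)
Conditions: nBuLi, THF, –78 °C; then 2, BF3·OEt2, –78 °C; aq. NH4Cl
Reagents that add atoms: none
Why: Bromine–lithium exchange gives the 3‑furyllithium, which opens BF3‑activated oxetane by SN2 (organolithium opening of a strained ether) at –78 °C before it can isomerise to the 2‑lithio species.

**Step 2**
Reactants: 4 3-(furan-3-yl)propan-1-ol
Product: 5 3-(3-iodopropyl)furan
Conditions: I2, PPh3, imidazole, CH2Cl2, 0 → 20 °C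
Reagents that add atoms: iodine, II
Why: Appel iodination of a primary alcohol (SN2 on the alkoxyphosphonium ion) is mild enough for the furan.

**Step 3**
Reactants: 5 3-(3-iodopropyl)furan
Product: 6 3-(pent-4-yn-1-yl)furan
Conditions: LiC≡CH·H2NCH2CH2NH2, DMSO, 20 °C
Reagents that add atoms: lithium acetylide ethylenediamine complex, [Li]C#C.NCCN
Why: SN2 alkylation of acetylide by an unhindered primary iodide in a dipolar aprotic solvent.

**Step 4**
Reactants: 6 3-(pent-4-yn-1-yl)furan
Product: 8 3-[(4E)-5-iodo-4-methylpent-4-en-1-yl]furan, via alkenyldimethylalane 7 (not isolated)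
Conditions: AlMe3 (2 equiv), Cp2ZrCl2 (0.2 equiv), H2O (1 equiv), CH2Cl2, –20 °C; then I2, THF, –20 °C
Reagents that add atoms: trimethylaluminium, C[Al](C)C; iodine, II
Why: Negishi zirconium‑catalysed carboalumination adds methyl and aluminium syn across the terminal alkyne with aluminium on the terminal carbon, and iodinolysis with retention gives the (E)‑iodide.

**Step 5**
Reactants: 8 3-[(4E)-5-iodo-4-methylpent-4-en-1-yl]furan
Product: 12 3-[(4E,6Z)-7-iodo-4-methylhepta-4,6-dien-1-yl]furan, via alkenyllithium 9 (not isolated), via lithium dialkenylcuprate 10 (not isolated), via lithium bis(dienyl)cuprate 11 (not isolated)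
Conditions: tBuLi (2.0 equiv), Et2O, –78 °C; CuBr·SMe2 (0.5 equiv), –40 °C; HC≡CH (1.1 equiv), –50 → –25 °C; I2, THF, –78 → 0 °C
Reagents that add atoms: acetylene, C#C; iodine, II
Why: Iodine–lithium exchange with retention, then Normant syn‑carbocupration of acetylene, places copper cis to the alkenyl group, and iodinolysis with retention gives the new double bond as the (Z)‑iodide.

**Step 6**
Reactants: 13 hex-4-yn-1-ol
Product: 14 hex-4-yn-1-yl 2,4,6-triisopropylbenzoate
Conditions: 2,4,6-triisopropylbenzoyl chloride, Et3N, DMAP (cat.), CH2Cl2, 40 °C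
Reagents that add atoms: 2,4,6-triisopropylbenzoyl chloride, CC(C)c1cc(C(C)C)c(C(Cl)=O)c(C(C)C)c1
Why: Acylation of the primary alcohol gives the hindered benzoate that directs α‑lithiation and later acts as the leaving group.

**Step 7**
Reactants: 14 hex-4-yn-1-yl 2,4,6-triisopropylbenzoate
Product: 17 2-[(2S)-hept-5-yn-2-yl]-4,4,5,5-tetramethyl-1,3,2-dioxaborolane, via α-lithiated benzoate 15 (not isolated), via lithium boronate complex 16 (not isolated)
Conditions: sBuLi, (–)-sparteine, Et2O, –78 °C, 5 h; methylboronic acid pinacol ester, –78 °C, 1 h; then 35 °C, 16 h; aq. NH4Cl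
Reagents that add atoms: methylboronic acid pinacol ester, CB1OC(C)(C)C(C)(C)O1
Why: Hoppe–Aggarwal lithiation–borylation: sBuLi/(–)-sparteine removes the pro‑S α‑hydrogen, borylation goes with retention, and methyl then undergoes a stereospecific 1,2‑metallate shift from boron to carbon with inversion as the benzoate leaves, which sets the (S) methyl stereocentre (expected er about 96:4).

**Step 8**
Reactants: 17 2-[(2S)-hept-5-yn-2-yl]-4,4,5,5-tetramethyl-1,3,2-dioxaborolane
Product: 19 2-[(2S,5E)-6-bromohept-5-en-2-yl]-4,4,5,5-tetramethyl-1,3,2-dioxaborolane, via alkenylzirconocene chloride 18 (not isolated)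
Conditions: Cp2Zr(H)Cl (2.2 equiv), THF, 20 → 50 °C; then N-bromosuccinimide, 0 °C
Reagents that add atoms: N-bromosuccinimide, O=C1CCC(=O)N1Br
Why: Syn‑hydrozirconation of the internal alkyne, equilibrated by excess Cp2Zr(H)Cl to the isomer with zirconium on the methyl‑bearing carbon (roughly 10:1 expected, minor regioisomer removed by chromatography), then bromination with retention gives the (E)‑2‑bromoalkene while the boronic ester is inert.

**Step 9**
Reactants: 19 2-[(2S,5E)-6-bromohept-5-en-2-yl]-4,4,5,5-tetramethyl-1,3,2-dioxaborolane; 12 3-[(4E,6Z)-7-iodo-4-methylhepta-4,6-dien-1-yl]furan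
Product: 23 3-[(4E,6E,8S,11E)-12-bromo-4,8-dimethyltrideca-4,6,11-trien-1-yl]furan, via dienyllithium 20 (not isolated), via lithium boronate complex 21 (not isolated), via β-iodoboronic ester 22 (not isolated)
Conditions: 12 (1.3 equiv), tBuLi (2.6 equiv), Et2O, –78 °C; 19, THF, –78 °C; I2, THF, –78 °C; NaOMe, MeOH, –78 → 20 °C
Reagents that add atoms: none
Why: Proposed new method: a Zweifel‑type coupling run with a conjugated (1Z,3E)‑dienyllithium and an unactivated secondary boronic ester, a partner class on which it has, to my knowledge, not been shown; the dienyllithium adds to boron, iodine attacks the β‑carbon of the boron‑bound alkene (the least hindered, most activated site, whereas the distal alkene ends in a fully substituted carbon), the secondary alkyl group shifts 1,2 from boron to the α‑carbon anti to iodine with retention at C8, and methoxide‑induced anti‑elimination of boron and iodine turns the (Z) alkene into the (6E) alkene, so the C7–C8 bond and the (E,E)‑diene form in one flask; the closest known reaction type is the Zweifel olefination of secondary boronic esters with simple alkenyllithiums.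

**Step 10**
Reactants: 23 3-[(4E,6E,8S,11E)-12-bromo-4,8-dimethyltrideca-4,6,11-trien-1-yl]furan; 24 methyl (2R)-oxirane-2-carboxylate; 25 propanoyl chloride
Product: 29 methyl (2R,4E,8S,9E,11E)-15-(furan-3-yl)-4,8,12-trimethyl-2-(propanoyloxy)pentadeca-4,9,11-trienoate, via alkenyllithium 26 (not isolated), via alkenylmagnesium bromide 27 (not isolated), via bromomagnesium alkoxide 28 (not isolated)
Conditions: tBuLi (2.0 equiv), Et2O, –78 °C; MgBr2·OEt2, –78 → –40 °C; CuI (15 mol%), 24 (1.5 equiv), THF, –40 → –20 °C; then 25, –20 → 0 °C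
Reagents that add atoms: none
Why: Bromine–lithium exchange and transmetalation go with retention, and CuI‑catalysed SN2 opening of the glycidate at its CH2 carbon (epoxide opening by an alkenylcopper species) leaves the epoxide stereocentre untouched as the (2R) carbinol, which is O‑acylated in the same flask.

**Step 11**
Reactants: 29 methyl (2R,4E,8S,9E,11E)-15-(furan-3-yl)-4,8,12-trimethyl-2-(propanoyloxy)pentadeca-4,9,11-trienoate
Product: 30 (5R)-5-[(2E,6S,7E,9E)-13-(furan-3-yl)-2,6,10-trimethyltrideca-2,7,9-trien-1-yl]-4-hydroxy-3-methylfuran-2(5H)-one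
Conditions: LiN(SiMe3)2 (2.5 equiv), THF, –78 → –20 °C; dilute aq. HCl to pH 3, 0 °C
Reagents that add atoms: none
Why: Dieckmann (intramolecular Claisen) condensation of the propanoate enolate onto the methyl ester closes the 3‑methyltetronic acid at low temperature, so C5 is not epimerised and the furan and diene see only a brief, mild acid work‑up.

**Compound list**

1 | 3-bromofuran | Brc1ccoc1 | starting material
2 | oxetane | C1COC1 | starting material
3 | furan-3-yllithium | [Li]c1ccoc1 | intermediate
4 | 3-(furan-3-yl)propan-1-ol | OCCCc1ccoc1 | intermediate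
5 | 3-(3-iodopropyl)furan | ICCCc1ccoc1 | intermediate
6 | 3-(pent-4-yn-1-yl)furan | C#CCCCc1ccoc1 | intermediate
7 | [(1E)-5-(furan-3-yl)-2-methylpent-1-en-1-yl]dimethylalane | C[Al](C)/C=C(\C)CCCc1ccoc1 | intermediate
8 | 3-[(4E)-5-iodo-4-methylpent-4-en-1-yl]furan | I/C=C(\C)CCCc1ccoc1 | intermediate
9 | [(1E)-5-(furan-3-yl)-2-methylpent-1-en-1-yl]lithium | [Li]/C=C(\C)CCCc1ccoc1 | intermediate
10 | lithium bis[(1E)-5-(furan-3-yl)-2-methylpent-1-en-1-yl]cuprate | [Li+].C\C(CCCc1ccoc1)=C/[Cu-]/C=C(\C)CCCc1ccoc1 | intermediate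
11 | lithium bis[(1Z,3E)-7-(furan-3-yl)-4-methylhepta-1,3-dien-1-yl]cuprate | [Li+].C\C(CCCc1ccoc1)=C/C=C\[Cu-]/C=C\C=C(/C)CCCc1ccoc1 | intermediate
12 | 3-[(4E,6Z)-7-iodo-4-methylhepta-4,6-dien-1-yl]furan | I/C=C\C=C(/C)CCCc1ccoc1 | intermediate
13 | hex-4-yn-1-ol | CC#CCCCO | starting material
14 | hex-4-yn-1-yl 2,4,6-triisopropylbenzoate | CC#CCCCOC(=O)c1c(C(C)C)cc(C(C)C)cc1C(C)C | intermediate
15 | (1S)-1-lithiohex-4-yn-1-yl 2,4,6-triisopropylbenzoate (as its sparteine complex) | [Li][C@@H](CCC#CC)OC(=O)c1c(C(C)C)cc(C(C)C)cc1C(C)C | intermediate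
16 | lithium methyl(pinacolato)[(1S)-1-(2,4,6-triisopropylbenzoyloxy)hex-4-yn-1-yl]borate | [Li+].C[B-]1(OC(C)(C)C(C)(C)O1)[C@@H](CCC#CC)OC(=O)c1c(C(C)C)cc(C(C)C)cc1C(C)C | intermediate
17 | 2-[(2S)-hept-5-yn-2-yl]-4,4,5,5-tetramethyl-1,3,2-dioxaborolane | C[C@@H](CCC#CC)B1OC(C)(C)C(C)(C)O1 | intermediate
18 | chlorobis(cyclopentadienyl)[(2E,6S)-6-(pinacolatoboryl)hept-2-en-2-yl]zirconium | C/C(=C\CC[C@H](C)B1OC(C)(C)C(C)(C)O1)[Zr](Cl)(C1C=CC=C1)C1C=CC=C1 | intermediate
19 | 2-[(2S,5E)-6-bromohept-5-en-2-yl]-4,4,5,5-tetramethyl-1,3,2-dioxaborolane | Br/C(C)=C/CC[C@H](C)B1OC(C)(C)C(C)(C)O1 | intermediate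
20 | [(1Z,3E)-7-(furan-3-yl)-4-methylhepta-1,3-dien-1-yl]lithium | [Li]/C=C\C=C(/C)CCCc1ccoc1 | intermediate
21 | lithium [(2S,5E)-6-bromohept-5-en-2-yl][(1Z,3E)-7-(furan-3-yl)-4-methylhepta-1,3-dien-1-yl](pinacolato)borate | [Li+].Br/C(C)=C/CC[C@H](C)[B-]1(OC(C)(C)C(C)(C)O1)/C=C\C=C(/C)CCCc1ccoc1 | intermediate
22 | 2-[(4E,8S,11E)-12-bromo-1-(furan-3-yl)-6-iodo-4,8-dimethyltrideca-4,11-dien-7-yl]-4,4,5,5-tetramethyl-1,3,2-dioxaborolane (anti adduct at C6/C7; one of the two C6/C7 diastereomers is drawn, both give 23) | Br/C(C)=C/CC[C@H](C)[C@H](B1OC(C)(C)C(C)(C)O1)[C@H](I)/C=C(\C)CCCc1ccoc1 | intermediate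
23 | 3-[(4E,6E,8S,11E)-12-bromo-4,8-dimethyltrideca-4,6,11-trien-1-yl]furan | Br/C(C)=C/CC[C@H](C)/C=C/C=C(\C)CCCc1ccoc1 | intermediate
24 | methyl (2R)-oxirane-2-carboxylate (methyl (R)-glycidate) | COC(=O)[C@H]1CO1 | starting material
25 | propanoyl chloride | CCC(Cl)=O | starting material
26 | alkenyllithium from 23 (Li in place of Br, geometry retained) | [Li]/C(C)=C/CC[C@H](C)/C=C/C=C(\C)CCCc1ccoc1 | intermediate
27 | alkenylmagnesium bromide from 26 (MgBr in place of Li, geometry retained) | Br[Mg]/C(C)=C/CC[C@H](C)/C=C/C=C(\C)CCCc1ccoc1 | intermediate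
28 | bromomagnesium alkoxide of methyl (2R,4E,8S,9E,11E)-15-(furan-3-yl)-2-hydroxy-4,8,12-trimethylpentadeca-4,9,11-trienoate | COC(=O)[C@H](O[Mg]Br)C/C(C)=C/CC[C@H](C)/C=C/C=C(\C)CCCc1ccoc1 | intermediate
29 | methyl (2R,4E,8S,9E,11E)-15-(furan-3-yl)-4,8,12-trimethyl-2-(propanoyloxy)pentadeca-4,9,11-trienoate | COC(=O)[C@H](OC(=O)CC)C/C(C)=C/CC[C@H](C)/C=C/C=C(\C)CCCc1ccoc1 | intermediate
30 | (5R)-5-[(2E,6S,7E,9E)-13-(furan-3-yl)-2,6,10-trimethyltrideca-2,7,9-trien-1-yl]-4-hydroxy-3-methylfuran-2(5H)-one | CC1=C(O)[C@@H](C/C(C)=C/CC[C@H](C)/C=C/C=C(\C)CCCc2ccoc2)OC1=O | target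

**Totals**

Total step count: 11. Longest linear sequence: 8 (steps 1, 2, 3, 4, 5, 9, 10, 11).

**Three steps most likely to fail**

Step 9 (the proposed new step). Iodine could attack the distal trisubstituted alkene or the furan, or the dienylboronate could react at its far end and then eliminate 1,4 with loss of geometric control. The fallback uses known chemistry only, sets out from 19 and comes back at 23. Zweifel vinylation of 19 (vinylmagnesium bromide, THF, then I2 and NaOMe/MeOH, –78 → 20 °C) gives (2E,6S)-2-bromo-6-methylocta-2,7-diene F1. Cross‑metathesis of F1 with vinylboronic acid pinacol ester (second‑generation Hoveyda–Grubbs catalyst, CH2Cl2, 40 °C) gives 2-[(1E,3S,6E)-7-bromo-3-methylocta-1,6-dien-1-yl]-4,4,5,5-tetramethyl-1,3,2-dioxaborolane F2. Suzuki–Miyaura coupling of F2 with the (E)‑iodide 8 (Pd(PPh3)4, aqueous K3PO4, THF, 20 °C, where the alkenyl bromide is left alone) gives 23. Step 5 is then not needed.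

Step 10. tBuLi may add to the diene, the alkenylmagnesium species may attack the glycidate ester, and the in‑flask acylation may be incomplete. The fallback sets out from 23 and comes back at 29. A nickel‑catalysed reductive cross‑electrophile coupling of 23 with 24 (NiCl2(dme), 2,2'-bipyridine, NaI, Et3N·HCl, Mn powder, DMPU, 20 °C) replaces the organometallic route: iodide opens the epoxide at CH2 and the alkyl radical formed is captured by the alkenylnickel species. This gives methyl (2R,4E,8S,9E,11E)-15-(furan-3-yl)-2-hydroxy-4,8,12-trimethylpentadeca-4,9,11-trienoate F4, which is isolated and acylated with 25 (pyridine, DMAP, CH2Cl2, 0 °C) to 29.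

Step 7. Methyl migration in the boronate complex may be slow, and the er may erode while sparteine is present. The fallback sets out from 14 and comes back at 17. Lithiation of 14 (sBuLi, (–)-sparteine, Et2O, –78 °C) and trapping with Me3SnCl gives (1S)-1-(trimethylstannyl)hex-4-yn-1-yl 2,4,6-triisopropylbenzoate F3, which is purified and its er measured. Tin–lithium exchange of F3 (nBuLi, Et2O, –78 °C, retention) regenerates the carbenoid without diamine; methylboronic acid pinacol ester and warming to 35 °C then give 17.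

**Further compounds**

F1 | step 9 | (2E,6S)-2-bromo-6-methylocta-2,7-diene | Br/C(C)=C/CC[C@H](C)C=C
F2 | step 9 | 2-[(1E,3S,6E)-7-bromo-3-methylocta-1,6-dien-1-yl]-4,4,5,5-tetramethyl-1,3,2-dioxaborolane | Br/C(C)=C/CC[C@H](C)/C=C/B1OC(C)(C)C(C)(C)O1
F3 | step 7 | (1S)-1-(trimethylstannyl)hex-4-yn-1-yl 2,4,6-triisopropylbenzoate | C[Sn](C)(C)[C@@H](CCC#CC)OC(=O)c1c(C(C)C)cc(C(C)C)cc1C(C)C
F4 | step 10 | methyl (2R,4E,8S,9E,11E)-15-(furan-3-yl)-2-hydroxy-4,8,12-trimethylpentadeca-4,9,11-trienoate | COC(=O)[C@H](O)C/C(C)=C/CC[C@H](C)/C=C/C=C(\C)CCCc1ccoc1
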